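## Retrosynthetic overview
1. The target is the mono-opened form of a C2-symmetric bis-lactone, so the last operation opens one of two equivalent γ-lactones.
2. The bis-lactone comes from two identical chromanone-lactone monomers by C6–C6′ oxidative phenol coupling, ortho to the 5-OH.
3. The monomer comes from its butenolide by hydride delivery anti to the chromanone. This sets the C–CH3 centre, and the same step resolves the racemate.
4. Key disconnection (step 5): the crowded C2–C2′(γ) bond is cut to methyl 5-hydroxychromone-2-carboxylate and a 2-silyloxy-4-methylfuran, which are joined by a photoredox radical–radical coupling.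
5. Ring order: benzene ring (resorcinol), then the pyranone (ortho-lithiation/acylation, oxalate Claisen, cyclodehydration), then the lactone ring brought in intact from 4-methylbutenolide, then the biaryl bond.

Assumption 1: the biaryl axis carries only two ortho OH groups and rotates freely, so no axial descriptor is needed, as in the given SMILES.
Assumption 2: (R)-p-tol-BINAP is taken as the ligand antipode matched to the (2S,2′R) butenolide. If a test run shows the reverse, the (S)-ligand is used and nothing else changes.

## Route

Step 1
Reactants: 1 resorcinol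
Product: 2 1,3-bis(methoxymethoxy)benzene
Conditions: NaH (2.3 equiv), MOMCl (2.3 equiv), DMF, 0 °C to rt
Reagents that add atoms: chloromethyl methyl ether (MOMCl), COCCl
Why: Williamson-type MOM protection masks both phenols and turns them into cooperating ortho-directing groups; no stereocentre is involved.

Step 2
Reactants: 2 1,3-bis(methoxymethoxy)benzene; 3 N-methoxy-N-methylacetamide
Product: 5 1-[2,6-bis(methoxymethoxy)phenyl]ethan-1-one, via aryllithium 4 (not isolated)
Conditions: n-BuLi (1.1 equiv), THF, 0 °C, 1 h; then 3, −78 °C to rt; H2O quench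
Reagents that add atoms: none
Why: Directed ortho-metalation takes place at the carbon flanked by both MOM ethers, and the Weinreb ketone synthesis stops at the ketone because the chelated adduct survives until the quench.

Step 3
Reactants: 5 1-[2,6-bis(methoxymethoxy)phenyl]ethan-1-one; 6 dimethyl oxalate
Product: 8 methyl 5-hydroxy-4-oxo-4H-chromene-2-carboxylate, via diketo ester 7 (not isolated)
Conditions: NaOMe (1.5 equiv), MeOH–THF, reflux; then conc. HCl, MeOH, reflux
Reagents that add atoms: none
Why: A crossed Claisen condensation with non-enolisable oxalate gives the 2,4-diketo ester, then HCl/MeOH removes both MOM acetals and drives the cyclodehydration to the chromone, leaving the second OH as the hydrogen-bonded 5-OH.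

Step 4
Reactants: 9 4-methylfuran-2(5H)-one
Product: 10 tert-butyl(dimethyl)[(4-methylfuran-2-yl)oxy]silane
Conditions: TBSOTf (1.1 equiv), Et3N (1.3 equiv), CH2Cl2, 0 °C
Reagents that add atoms: tert-butyldimethylsilyl triflate (TBSOTf), CC(C)(C)[Si](C)(C)OS(=O)(=O)C(F)(F)F
Why: Soft enolisation (O-silylation, then γ-deprotonation) aromatises the butenolide to the electron-rich 2-silyloxyfuran.

Step 5
Reactants: 8 methyl 5-hydroxy-4-oxo-4H-chromene-2-carboxylate; 10 tert-butyl(dimethyl)[(4-methylfuran-2-yl)oxy]silane
Product: 12 rac-methyl (2S*)-5-hydroxy-2-[(2R*)-3-methyl-5-oxo-2,5-dihydrofuran-2-yl]-4-oxochromane-2-carboxylate, via silyl enol ether 11 (not isolated)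
Conditions: [Ir(dF(CF3)ppy)2(dtbbpy)]PF6 (2 mol %), 10 (2.5 equiv), degassed MeCN, 450 nm LEDs, 0 °C; then 1 M HCl, THF, rt
Reagents that add atoms: none
Why: Proposed new method: this is the key step, a redox-neutral radical–radical (radical-ion-pair) vinylogous coupling in which excited Ir(III) (about +1.2 V vs SCE) oxidises 10 (estimated +1.0 V) to its radical cation, which passes on its silyl group and becomes the γ-butenolidyl radical, while the Ir(II) formed (−1.37 V) reduces 8, whose C4=O is activated by the internal 5-OH hydrogen bond (estimated −1.1 to −1.2 V), to a 4-oxy-allyl radical with spin on the captodative C2 and a node at C3; this radical cannot dimerise because that would join two quaternary carbons, so it is persistent and by the persistent-radical effect captures the transient butenolidyl radical at its γ-carbon, forming the C2–C2′ bond where a Giese addition would prefer the less hindered C3, after which O-silylation gives 11 and acid gives 12; both new stereocentres arise in the coupling, and the rel-(2S,2′R) isomer is expected from the staggered approach that places the lactone C–O antiperiplanar to C2–O1, the γ-H over the chromene ring and the methyl-bearing carbon next to the small O1 (the product is racemic and the minor epimer is removed on silica); the closest known reaction types are electron-transfer Mukaiyama–Michael additions of ketene silyl acetals to enones and photoredox couplings of persistent ketyl or arene radical anions with allylic radicals.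

Step 6
Reactants: 12 rac-methyl (2S*)-5-hydroxy-2-[(2R*)-3-methyl-5-oxo-2,5-dihydrofuran-2-yl]-4-oxochromane-2-carboxylate
Product: 13 methyl (2S)-5-hydroxy-2-[(2R,3S)-3-methyl-5-oxooxolan-2-yl]-4-oxochromane-2-carboxylate
Conditions: Cu(OAc)2·H2O (5 mol %), (R)-p-tol-BINAP (5.5 mol %), (MeO)2MeSiH (0.55 equiv), t-BuOH (1.5 equiv), toluene, −20 °C, stopped at about 48 % conversion
Reagents that add atoms: none
Why: This is a copper hydride asymmetric conjugate reduction run as a kinetic resolution, in which hydride enters C3′ anti to the bulky C2′ substituent and so places CH3 cis to it (3′S), and only in the (2S,2′R) enantiomer does this substrate bias match the face preferred by the ligand, so 13 forms quickly while the (2R,2′S) enantiomer stays behind and the deactivated hydrogen-bonded aryl ketone and the esters are untouched.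

Step 7
Reactants: 13 methyl (2S)-5-hydroxy-2-[(2R,3S)-3-methyl-5-oxooxolan-2-yl]-4-oxochromane-2-carboxylate (2 molecules)
Product: 14 dimethyl (2S,2′S)-5,5′-dihydroxy-2,2′-bis[(2R,3S)-3-methyl-5-oxooxolan-2-yl]-4,4′-dioxo-6,6′-bichromane-2,2′-dicarboxylate
Conditions: VOF3 (1.2 equiv per 13), TFA–CH2Cl2, 0 °C
Reagents that add atoms: none
Why: In this vanadium(V)-mediated oxidative phenol coupling the 5-O/4-C=O vanadium chelate gives a phenoxyl radical that couples at C6, ortho to OH and para to O1 (C8 coupling should need C6 to be blocked), no sp3 centre is touched in the acidic medium, and the heterochiral dimer from residual minor enantiomer is a separable diastereomer, so the ee rises (Horeau effect).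

Step 8
Reactants: 14 dimethyl (2S,2′S)-5,5′-dihydroxy-2,2′-bis[(2R,3S)-3-methyl-5-oxooxolan-2-yl]-4,4′-dioxo-6,6′-bichromane-2,2′-dicarboxylate
Product: 16 (3S,4R)-4-hydroxy-4-[(2S)-5-hydroxy-6-{(2S)-5-hydroxy-2-(methoxycarbonyl)-2-[(2R,3S)-3-methyl-5-oxooxolan-2-yl]-4-oxochroman-6-yl}-2-(methoxycarbonyl)-4-oxochroman-2-yl]-3-methylbutanoic acid (target), via trilithium salt 15 (not isolated)
Conditions: LiOH (3.0 equiv), THF–H2O, 0 °C; then 0.5 M HCl to pH 4, 0 °C; reversed-phase separation, recovered 14 recycled
Reagents that add atoms: lithium hydroxide, [Li+].[OH-]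
Why: In this saponification two equivalents of base go to the phenols and the third opens one unhindered γ-lactone carbonyl much faster than the neopentyl-type methyl esters react, giving statistical mono-opening of two homotopic lactones (about 50 % at most, with 14 and the relactonised doubly opened acid recycled), and acyl–oxygen cleavage followed by cold mild acidification leaves every stereocentre intact and avoids relactonisation.

## Compound list
1 | resorcinol | Oc1cccc(O)c1 | starting material
2 | 1,3-bis(methoxymethoxy)benzene | COCOc1cccc(OCOC)c1 | intermediate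
3 | N-methoxy-N-methylacetamide | CC(=O)N(C)OC | starting material
4 | 2,6-bis(methoxymethoxy)phenyllithium | [Li]c1c(OCOC)cccc1OCOC | intermediate (not isolated)
5 | 1-[2,6-bis(methoxymethoxy)phenyl]ethan-1-one | CC(=O)c1c(OCOC)cccc1OCOC | intermediate
6 | dimethyl oxalate | COC(=O)C(=O)OC | starting material
7 | methyl 4-[2,6-bis(methoxymethoxy)phenyl]-2,4-dioxobutanoate | COCOc1cccc(OCOC)c1C(=O)CC(=O)C(=O)OC | intermediate (not isolated)
8 | methyl 5-hydroxy-4-oxo-4H-chromene-2-carboxylate | COC(=O)c1cc(=O)c2c(O)cccc2o1 | intermediate
9 | 4-methylfuran-2(5H)-one | CC1=CC(=O)OC1 | starting material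
10 | tert-butyl(dimethyl)[(4-methylfuran-2-yl)oxy]silane | Cc1coc(O[Si](C)(C)C(C)(C)C)c1 | intermediate
11 | rac-methyl (2S*)-4-(tert-butyldimethylsilyloxy)-5-hydroxy-2-[(2R*)-3-methyl-5-oxo-2,5-dihydrofuran-2-yl]-2H-chromene-2-carboxylate (racemate, one enantiomer drawn) | COC(=O)[C@@]1([C@@H]2OC(=O)C=C2C)C=C(O[Si](C)(C)C(C)(C)C)c2c(O)cccc2O1 | intermediate (not isolated)
12 | rac-methyl (2S*)-5-hydroxy-2-[(2R*)-3-methyl-5-oxo-2,5-dihydrofuran-2-yl]-4-oxochromane-2-carboxylate (racemate, the enantiomer carried on is drawn) | COC(=O)[C@@]1([C@@H]2OC(=O)C=C2C)CC(=O)c2c(O)cccc2O1 | intermediate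
13 | methyl (2S)-5-hydroxy-2-[(2R,3S)-3-methyl-5-oxooxolan-2-yl]-4-oxochromane-2-carboxylate | COC(=O)[C@@]1([C@@H]2OC(=O)C[C@@H]2C)CC(=O)c2c(O)cccc2O1 | intermediate
14 | dimethyl (2S,2′S)-5,5′-dihydroxy-2,2′-bis[(2R,3S)-3-methyl-5-oxooxolan-2-yl]-4,4′-dioxo-6,6′-bichromane-2,2′-dicarboxylate | COC(=O)[C@@]1([C@@H]2OC(=O)C[C@@H]2C)CC(=O)c2c(ccc(-c3ccc4c(c3O)C(=O)C[C@@](C(=O)OC)([C@@H]3OC(=O)C[C@@H]3C)O4)c2O)O1 | intermediate
15 | trilithium salt of 16 (carboxylate and both phenolates) | COC(=O)[C@@]1([C@H](O)[C@@H](C)CC(=O)[O-])CC(=O)c2c(ccc(-c3ccc4c(c3[O-])C(=O)C[C@@](C(=O)OC)([C@@H]3OC(=O)C[C@@H]3C)O4)c2[O-])O1.[Li+].[Li+].[Li+] | intermediate (not isolated)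
16 | CNP0517857.1, mono-seco acid of 14 | COC(=O)[C@@]1([C@H](O)[C@@H](C)CC(=O)O)CC(=O)c2c(ccc(-c3ccc4c(c3O)C(=O)C[C@@](C(=O)OC)([C@@H]3OC(=O)C[C@@H]3C)O4)c2O)O1 | target

Total step count: 8. Longest linear sequence: 7 (steps 1, 2, 3, 5, 6, 7, 8).

## The three steps most likely to fail

**Step 5 (radical–radical coupling).** The reaction is unprecedented. Back electron transfer, butenolide homodimer, net reduction of 8 to the chromanone, sensitised [2+2] addition or the wrong C2′ epimer could all dominate.

**Step 7 (oxidative phenol coupling).** The phenol is electron-poor, so 6,8′-linked isomers, oligomers or no reaction are all possible.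

The fallback sets out from 13 and builds the axis by metal-mediated coupling instead of C–H oxidation. Iodination ortho to the phenol (BnNMe3·ICl2, CaCO3; any C8 isomer is separated) gives the 6-iodide F1. Pd-catalysed stannylation with (Me3Sn)2 gives the 6-trimethylstannane F2. CuCl in DMA under air then homocouples F2, and the route is rejoined at 14.

**Step 8 (mono-opening of the bis-lactone).** The yield has a statistical ceiling. The base could also trigger retro-oxa-Michael or Dieckmann chemistry, and the product could relactonise on work-up.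

The fallback sets out from 13 and makes the two halves different before they are joined, so no selectivity between equal lactones is needed. Part of the 6-iodide F1 is fully saponified at its single lactone (LiOH, 0 °C, then pH 4) to the iodo seco acid F3. F3 is then joined to the 6-trimethylstannane F2 by a neutral Stille cross-coupling (Pd2(dba)3, AsPh3, CuTC, DMF, rt). This rejoins the route directly at 16.

## Further compounds
F1 | step 7 | methyl (2S)-5-hydroxy-6-iodo-2-[(2R,3S)-3-methyl-5-oxooxolan-2-yl]-4-oxochromane-2-carboxylate | COC(=O)[C@@]1([C@@H]2OC(=O)C[C@@H]2C)CC(=O)c2c(O)c(I)ccc2O1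
F2 | step 7 | methyl (2S)-5-hydroxy-2-[(2R,3S)-3-methyl-5-oxooxolan-2-yl]-4-oxo-6-(trimethylstannyl)chromane-2-carboxylate | COC(=O)[C@@]1([C@@H]2OC(=O)C[C@@H]2C)CC(=O)c2c(O)c([Sn](C)(C)C)ccc2O1
F3 | step 8 | (3S,4R)-4-hydroxy-4-[(2S)-5-hydroxy-6-iodo-2-(methoxycarbonyl)-4-oxochroman-2-yl]-3-methylbutanoic acid | COC(=O)[C@@]1([C@H](O)[C@@H](C)CC(=O)O)CC(=O)c2c(O)c(I)ccc2O1
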